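Cembrane numbering is used: ring C1–C14, acrylate C15–C17 on C1, lactone oxygen on C12. The route rests on cutting C1–C14 and O–C12. These two bonds tie the C13–C14 ethylene bridge into the seven-membered α-methylene lactone, and C1–C14 also closes the fourteen-membered carbocycle. C1 is the γ-carbon of the acrylate and C11/C12 carry vicinal oxygens, so the precursor is an acyclic chain ending in a (Z)-2-(chloromethyl)enoate and a vinyl-substituted cis-11,12-epoxide. One pot: hydroboration, copper-catalysed SN2′ macrocyclisation (C1–C14, C1 stereocentre, exocyclic methylene), then ester-carbonyl opening of the epoxide at C12 with inversion (lactone, free O11).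

Key step: step 15

Remark on numbering: compounds 9–19 are named with chain locants; the Why lines give the cembrane locants where they matter.
Remark on one catalyst: the sense of induction of the copper/bisphosphine catalyst at C1 in step 15 is not asserted; the ligand antipode that delivers 1R is the one to use.

Step 1
Reactants: 1 (Z)-3-methylpent-2-en-4-yn-1-ol
Product: 2 [(2R,3S)-3-ethynyl-3-methyloxiran-2-yl]methanol
Conditions: Ti(OiPr)4 (10 mol %), D-(−)-diethyl tartrate (12 mol %), t-BuOOH, 4 Å MS, CH2Cl2, −20 °C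
Reagents that add atoms: tert-butyl hydroperoxide, CC(C)(C)OO
Why: Sharpless asymmetric epoxidation, in which the allylic hydroxyl binds the titanium tartrate so that only the allylic alkene is epoxidised; D-(−)-tartrate should deliver oxygen to the face giving 2R, and because the alkene is Z the hydroxymethyl and ethynyl groups end up cis (3S).

Step 2
Reactants: 2 [(2R,3S)-3-ethynyl-3-methyloxiran-2-yl]methanol
Product: 3 (2S,3S)-2-ethynyl-3-(iodomethyl)-2-methyloxirane
Conditions: I2, PPh3, imidazole, CH2Cl2, 0 °C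
Reagents that add atoms: iodine, II
Why: Appel-type iodination, in which the primary alcohol is activated as an alkoxyphosphonium ion and displaced by iodide at CH2, so both epoxide centres are untouched (the descriptor change is a priority effect only).

Step 3
Reactants: 4 (R)-(−)-linalool
Product: 6 2-[(2S,5R)-5-ethenyl-5-methyloxolan-2-yl]propan-2-ol (cis-linalool oxide), via 6,7-epoxylinalool 5 (not isolated)
Conditions: D-fructose-derived Shi ketone (30 mol %), KHSO5 (as 2KHSO5·KHSO4·K2SO4), K2CO3, Bu4NHSO4 (cat.), MeCN/CH2(OMe)2/aq. Na2B4O7, 0 °C; then CSA (cat.), CH2Cl2, 0 °C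
Reagents that add atoms: potassium peroxymonosulfate, [K+].[O-]S(=O)(=O)OO
Why: Shi epoxidation, in which the chiral dioxirane attacks only the electron-rich trisubstituted alkene and should give the 6R epoxide; acid then lets the tertiary hydroxyl open it 5-exo-tet with inversion at C6, which fixes the cis oxolane (C7 S, C4 R of the cembrane, C4 coming from linalool).

Step 4
Reactants: 6 2-[(2S,5R)-5-ethenyl-5-methyloxolan-2-yl]propan-2-ol
Product: 7 (2R,5S)-2-ethenyl-2-methyl-5-(prop-1-en-2-yl)oxolane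
Conditions: Burgess reagent, THF, 50 °C
Reagents that add atoms: none
Why: Burgess dehydration by syn elimination of the sulfamate ester, in which the six methyl hydrogens are far more accessible than the single hindered ring methine, so the isopropenyl group should form in preference to the enol ether; no stereocentre is touched.

Step 5
Reactants: 7 (2R,5S)-2-ethenyl-2-methyl-5-(prop-1-en-2-yl)oxolane
Product: 8 (2R,5S)-5-acetyl-2-methyloxolane-2-carbaldehyde
Conditions: O3, CH2Cl2, −78 °C; then Me2S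
Reagents that add atoms: ozone, [O-][O+]=O
Why: Ozonolysis with reductive work-up cleaves both terminal alkenes to leave the methyl ketone and the aldehyde; the aldehyde α-carbon is quaternary and cannot epimerise.

Step 6
Reactants: 8 (2R,5S)-5-acetyl-2-methyloxolane-2-carbaldehyde
Product: 9 (4S,5R,8S)-5,8-epoxy-4-hydroxy-5-methyldec-1-en-9-one
Conditions: (−)-Ipc2B(allyl) [from (+)-α-pinene], Et2O, −78 °C; then HOCH2CH2NH2
Reagents that add atoms: (−)-B-allyldiisopinocampheylborane, C=CCB([C@@H]1C[C@@H]2C[C@H]([C@H]1C)C2(C)C)[C@@H]1C[C@@H]2C[C@H]([C@H]1C)C2(C)C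
Why: Brown allylboration through a closed six-membered transition state, in which the aldehyde reacts much faster than the methyl ketone at −78 °C and the reagent adds to the Si face (the sense that gives (S)-1-phenylbut-3-en-1-ol from benzaldehyde), setting C3 of the cembrane as S under reagent control.

Step 7
Reactants: 9 (4S,5R,8S)-5,8-epoxy-4-hydroxy-5-methyldec-1-en-9-one
Product: 10 (4S,5R,8S)-4-(tert-butyldimethylsilyloxy)-5,8-epoxy-5-methyldec-1-en-9-one
Conditions: TBSOTf, 2,6-lutidine, CH2Cl2, −78 °C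
Reagents that add atoms: tert-butyldimethylsilyl triflate, CC(C)(C)[Si](C)(C)OS(=O)(=O)C(F)(F)F
Why: Silyl triflate silylation of the hindered secondary alcohol, fast enough at −78 °C that the methyl ketone should not be converted into its silyl enol ether.

Step 8
Reactants: 10 (4S,5R,8S)-4-(tert-butyldimethylsilyloxy)-5,8-epoxy-5-methyldec-1-en-9-one, 3 (2S,3S)-2-ethynyl-3-(iodomethyl)-2-methyloxirane
Product: 11 (4S,5R,8S,12R,13S)-4-(tert-butyldimethylsilyloxy)-5,8:12,13-diepoxy-5,13-dimethylpentadec-1-en-14-yn-9-one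
Conditions: LiN(iPr)2, THF, −78 °C; then 3, DMPU, −78 to −20 °C
Reagents that add atoms: none
Why: Kinetic enolate alkylation, in which LiN(iPr)2 deprotonates the unhindered methyl group instead of the α-alkoxy methine and the enolate displaces the primary iodide by SN2 (forming C9–C10), while the hindered trisubstituted epoxide and the less acidic alkyne C–H stay spectators.

Step 9
Reactants: 11 (4S,5R,8S,12R,13S)-4-(tert-butyldimethylsilyloxy)-5,8:12,13-diepoxy-5,13-dimethylpentadec-1-en-14-yn-9-one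
Product: 12 (4S,5R,8S,9R,12R,13S)-4-(tert-butyldimethylsilyloxy)-5,8:12,13-diepoxy-5,9,13-trimethylpentadec-1-en-14-yn-9-ol
Conditions: MeMgBr, CH2Cl2/Et2O, −78 °C; then aq. NH4Cl
Reagents that add atoms: methylmagnesium bromide, C[Mg]Br
Why: Chelation-controlled Grignard addition (Cram cyclic model), in which magnesium bridges the ketone oxygen and the oxolane oxygen and methyl attacks from the side of the small ring C–H, which should give the 8R tertiary alcohol of the cembrane.

Step 10
Reactants: 12 (4S,5R,8S,9R,12R,13S)-4-(tert-butyldimethylsilyloxy)-5,8:12,13-diepoxy-5,9,13-trimethylpentadec-1-en-14-yn-9-ol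
Product: 13 (4S,5R,8S,9R,12R,13S)-4-(tert-butyldimethylsilyloxy)-5,8:12,13-diepoxy-5,9,13-trimethyl-9-(triethylsilyloxy)pentadec-1-en-14-yne
Conditions: TESOTf, 2,6-lutidine, CH2Cl2, −78 °C
Reagents that add atoms: triethylsilyl triflate, CC[Si](CC)(CC)OS(=O)(=O)C(F)(F)F
Why: Silyl triflate silylation of the tertiary alcohol at low temperature, needed so that this hydroxyl cannot open the epoxide (5-exo) in the acidic stage of step 15.

Step 11
Reactants: 13 (4S,5R,8S,9R,12R,13S)-4-(tert-butyldimethylsilyloxy)-5,8:12,13-diepoxy-5,9,13-trimethyl-9-(triethylsilyloxy)pentadec-1-en-14-yne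
Product: 14 (3S,4R,7S,8R,11R,12S)-3-(tert-butyldimethylsilyloxy)-4,7:11,12-diepoxy-4,8,12-trimethyl-8-(triethylsilyloxy)tetradec-13-ynal
Conditions: O3 (titrated, Sudan red 7B), CH2Cl2, −78 °C; then PPh3
Reagents that add atoms: ozone, [O-][O+]=O
Why: Ozonolysis, in which ozone reacts with the terminal alkene far faster than with the alkyne, so titrated ozone and a mild reductive work-up should give the β-silyloxy aldehyde (C1 of the cembrane).

Step 12
Reactants: 14 (3S,4R,7S,8R,11R,12S)-3-(tert-butyldimethylsilyloxy)-4,7:11,12-diepoxy-4,8,12-trimethyl-8-(triethylsilyloxy)tetradec-13-ynal, 15 tert-butyl acrylate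
Product: 16 tert-butyl (3RS,5S,6R,9S,10R,13R,14S)-5-(tert-butyldimethylsilyloxy)-6,9:13,14-diepoxy-3-hydroxy-6,10,14-trimethyl-2-methylidene-10-(triethylsilyloxy)hexadec-15-ynoate
Conditions: DABCO, 1,4-dioxane/H2O, rt
Reagents that add atoms: none
Why: Morita–Baylis–Hillman reaction, in which DABCO adds to the acrylate, the ammonium enolate adds to the aldehyde and loss of DABCO gives the α-methylene β-hydroxy ester; the new carbinol centre forms as a mixture, which does not matter because it becomes sp2 in step 14.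

Step 13
Reactants: 16 tert-butyl (3RS,5S,6R,9S,10R,13R,14S)-5-(tert-butyldimethylsilyloxy)-6,9:13,14-diepoxy-3-hydroxy-6,10,14-trimethyl-2-methylidene-10-(triethylsilyloxy)hexadec-15-ynoate
Product: 17 tert-butyl (3RS,5S,6R,9S,10R,13R,14S)-5-(tert-butyldimethylsilyloxy)-6,9:13,14-diepoxy-3-hydroxy-6,10,14-trimethyl-2-methylidene-10-(triethylsilyloxy)hexadec-15-enoate
Conditions: H2 (1 atm), Pd on CaCO3 poisoned with Pb(OAc)2, quinoline, EtOAc, rt
Reagents that add atoms: none
Why: Lindlar semi-hydrogenation stops at the alkene and leaves the acrylate and the epoxide alone; the vinyl group is unveiled only now because it would not have survived the two ozonolyses.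

Step 14
Reactants: 17 tert-butyl (3RS,5S,6R,9S,10R,13R,14S)-5-(tert-butyldimethylsilyloxy)-6,9:13,14-diepoxy-3-hydroxy-6,10,14-trimethyl-2-methylidene-10-(triethylsilyloxy)hexadec-15-enoate
Product: 18 tert-butyl (2Z,5S,6R,9S,10R,13R,14S)-5-(tert-butyldimethylsilyloxy)-2-(chloromethyl)-6,9:13,14-diepoxy-6,10,14-trimethyl-10-(triethylsilyloxy)hexadeca-2,15-dienoate
Conditions: N-chlorosuccinimide, Me2S, CH2Cl2, −30 to 0 °C
Reagents that add atoms: N-chlorosuccinimide, O=C1CCC(=O)N1Cl
Why: Corey–Kim-type chlorination, in which chloride displaces the alkoxysulfonium ion in an SN2′ sense at the methylene terminus to give the conjugated, thermodynamically preferred (Z)-2-(chloromethyl)enoate under neutral conditions that spare the vinyl epoxide.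

Step 15
Reactants: 18 tert-butyl (2Z,5S,6R,9S,10R,13R,14S)-5-(tert-butyldimethylsilyloxy)-2-(chloromethyl)-6,9:13,14-diepoxy-6,10,14-trimethyl-10-(triethylsilyloxy)hexadeca-2,15-dienoate
Product: 21 (1R,3S,4R,7S,8R,11R,12R)-3-(tert-butyldimethylsilyloxy)-4,7-epoxy-11-hydroxy-8-(triethylsilyloxy)cembr-15(17)-en-16,12-olide, via B-alkyl-9-BBN 19 (not isolated), via macrocyclic epoxy ester 20 (not isolated)
Conditions: 9-BBN, THF, 0 °C to rt; KOEt (1 equiv); slow addition to CuCl (10 mol %), DTBM-SEGPHOS (12 mol %, antipode chosen to deliver 1R), 1,4-dioxane, 40 °C, 2 mM; then CSA (20 mol %), CH2Cl2, rt, same flask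
Reagents that add atoms: none
Why: 9-BBN hydroborates only the vinyl group (boron on C14), ethoxide turns the borane into a borate that hands the C14 alkyl group to copper, and the alkylcopper adds to C1 of the enoate with loss of chloride (SN2′, addition–elimination), forming C1–C14 and the C15=C17 methylene; acid then lets the tert-butyl ester carbonyl open the protonated epoxide at the tertiary carbon C12, the tert-butyl cation leaving as isobutene. The closest known reaction types are the copper-catalysed γ-selective (also enantioselective) allyl–alkyl coupling of alkyl-9-BBN reagents with allylic chlorides, the copper-mediated SN2′ alkylation of 2-(halomethyl)alk-2-enoates and the acid-promoted lactonisation of epoxy tert-butyl esters. The carbocycle closes 14-exo-trig (C1 in the ring, C15 outside) and the lactone closes 7-exo-tet. C1 is set by the chiral bisphosphine on copper (facial selection on the enoate), C12 by stereospecific inversion of the cis-epoxide made in step 1, and C11 keeps its epoxide oxygen with retention. The step needs γ- over α-attack (secured by copper and by conjugation of the enoate), ring closure over oligomerisation (high dilution, slow addition of the borate), attack at C12 instead of C11 (tertiary centre, seven- against eight-membered ring) and a silent C8 oxygen (blocked as its triethylsilyl ether).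

Step 16
Reactants: 21 (1R,3S,4R,7S,8R,11R,12R)-3-(tert-butyldimethylsilyloxy)-4,7-epoxy-11-hydroxy-8-(triethylsilyloxy)cembr-15(17)-en-16,12-olide
Product: 22 (1R,3S,4R,7S,8R,11R,12R)-4,7-epoxy-3,8,11-trihydroxycembr-15(17)-en-16,12-olide
Conditions: HF·pyridine, pyridine/THF, 0 °C to rt
Reagents that add atoms: none
Why: Fluoride-driven cleavage of both silyl ethers through Si–F bond formation; the lactone, the acrylate and the tertiary alcohol should be stable to buffered HF·pyridine.

Step 17
Reactants: 22 (1R,3S,4R,7S,8R,11R,12R)-4,7-epoxy-3,8,11-trihydroxycembr-15(17)-en-16,12-olide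
Product: 23 querciformolide C, (1R,3S,4R,7S,8R,11R,12R)-3,11-diacetoxy-4,7-epoxy-8-hydroxycembr-15(17)-en-16,12-olide
Conditions: Ac2O, pyridine, DMAP (cat.), CH2Cl2, rt
Reagents that add atoms: acetic anhydride, CC(=O)OC(C)=O
Why: DMAP-catalysed acetylation should esterify the two secondary alcohols (C3, C11) much faster than the tertiary C8 hydroxyl, which stays free as in the target.

Compound list
1 | (Z)-3-methylpent-2-en-4-yn-1-ol | C#C/C(C)=C\CO | starting material
2 | [(2R,3S)-3-ethynyl-3-methyloxiran-2-yl]methanol | OC[C@H]1O[C@@]1(C)C#C | intermediate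
3 | (2S,3S)-2-ethynyl-3-(iodomethyl)-2-methyloxirane | IC[C@H]1O[C@@]1(C)C#C | intermediate
4 | (R)-(−)-linalool, (3R)-3,7-dimethylocta-1,6-dien-3-ol | C=C[C@](C)(O)CCC=C(C)C | starting material
5 | (3R,6R)-6,7-epoxylinalool, (3R)-5-[(2R)-3,3-dimethyloxiran-2-yl]-3-methylpent-1-en-3-ol (not isolated) | C=C[C@](C)(O)CC[C@H]1OC1(C)C | intermediate
6 | 2-[(2S,5R)-5-ethenyl-5-methyloxolan-2-yl]propan-2-ol (cis-linalool oxide) | C=C[C@@]1(C)CC[C@H](O1)C(C)(C)O | intermediate
7 | (2R,5S)-2-ethenyl-2-methyl-5-(prop-1-en-2-yl)oxolane | C=C[C@@]1(C)CC[C@H](O1)C(C)=C | intermediate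
8 | (2R,5S)-5-acetyl-2-methyloxolane-2-carbaldehyde | O=C[C@@]1(C)CC[C@H](O1)C(C)=O | intermediate
9 | (4S,5R,8S)-5,8-epoxy-4-hydroxy-5-methyldec-1-en-9-one | C=CC[C@H](O)[C@@]1(C)CC[C@H](O1)C(C)=O | intermediate
10 | (4S,5R,8S)-4-(tert-butyldimethylsilyloxy)-5,8-epoxy-5-methyldec-1-en-9-one | C=CC[C@H](O[Si](C)(C)C(C)(C)C)[C@@]1(C)CC[C@H](O1)C(C)=O | intermediate
11 | (4S,5R,8S,12R,13S)-4-(tert-butyldimethylsilyloxy)-5,8:12,13-diepoxy-5,13-dimethylpentadec-1-en-14-yn-9-one | C=CC[C@H](O[Si](C)(C)C(C)(C)C)[C@@]1(C)CC[C@H](O1)C(=O)CC[C@H]1O[C@@]1(C)C#C | intermediate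
12 | (4S,5R,8S,9R,12R,13S)-4-(tert-butyldimethylsilyloxy)-5,8:12,13-diepoxy-5,9,13-trimethylpentadec-1-en-14-yn-9-ol | C=CC[C@H](O[Si](C)(C)C(C)(C)C)[C@@]1(C)CC[C@H](O1)[C@](C)(O)CC[C@H]1O[C@@]1(C)C#C | intermediate
13 | (4S,5R,8S,9R,12R,13S)-4-(tert-butyldimethylsilyloxy)-5,8:12,13-diepoxy-5,9,13-trimethyl-9-(triethylsilyloxy)pentadec-1-en-14-yne | C=CC[C@H](O[Si](C)(C)C(C)(C)C)[C@@]1(C)CC[C@H](O1)[C@](C)(O[Si](CC)(CC)CC)CC[C@H]1O[C@@]1(C)C#C | intermediate
14 | (3S,4R,7S,8R,11R,12S)-3-(tert-butyldimethylsilyloxy)-4,7:11,12-diepoxy-4,8,12-trimethyl-8-(triethylsilyloxy)tetradec-13-ynal | O=CC[C@H](O[Si](C)(C)C(C)(C)C)[C@@]1(C)CC[C@H](O1)[C@](C)(O[Si](CC)(CC)CC)CC[C@H]1O[C@@]1(C)C#C | intermediate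
15 | tert-butyl acrylate | C=CC(=O)OC(C)(C)C | starting material
16 | tert-butyl (3RS,5S,6R,9S,10R,13R,14S)-5-(tert-butyldimethylsilyloxy)-6,9:13,14-diepoxy-3-hydroxy-6,10,14-trimethyl-2-methylidene-10-(triethylsilyloxy)hexadec-15-ynoate | C=C(C(=O)OC(C)(C)C)C(O)C[C@H](O[Si](C)(C)C(C)(C)C)[C@@]1(C)CC[C@H](O1)[C@](C)(O[Si](CC)(CC)CC)CC[C@H]1O[C@@]1(C)C#C | intermediate
17 | tert-butyl (3RS,5S,6R,9S,10R,13R,14S)-5-(tert-butyldimethylsilyloxy)-6,9:13,14-diepoxy-3-hydroxy-6,10,14-trimethyl-2-methylidene-10-(triethylsilyloxy)hexadec-15-enoate | C=C(C(=O)OC(C)(C)C)C(O)C[C@H](O[Si](C)(C)C(C)(C)C)[C@@]1(C)CC[C@H](O1)[C@](C)(O[Si](CC)(CC)CC)CC[C@H]1O[C@@]1(C)C=C | intermediate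
18 | tert-butyl (2Z,5S,6R,9S,10R,13R,14S)-5-(tert-butyldimethylsilyloxy)-2-(chloromethyl)-6,9:13,14-diepoxy-6,10,14-trimethyl-10-(triethylsilyloxy)hexadeca-2,15-dienoate | ClC/C(C(=O)OC(C)(C)C)=C\C[C@H](O[Si](C)(C)C(C)(C)C)[C@@]1(C)CC[C@H](O1)[C@](C)(O[Si](CC)(CC)CC)CC[C@H]1O[C@@]1(C)C=C | intermediate
19 | tert-butyl (2Z,5S,6R,9S,10R,13R,14S)-16-(9-borabicyclo[3.3.1]nonan-9-yl)-5-(tert-butyldimethylsilyloxy)-2-(chloromethyl)-6,9:13,14-diepoxy-6,10,14-trimethyl-10-(triethylsilyloxy)hexadec-2-enoate (not isolated) | ClC/C(C(=O)OC(C)(C)C)=C\C[C@H](O[Si](C)(C)C(C)(C)C)[C@@]1(C)CC[C@H](O1)[C@](C)(O[Si](CC)(CC)CC)CC[C@H]1O[C@@]1(C)CCB1C2CCCC1CCC2 | intermediate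
20 | tert-butyl 2-[(1R,3S,4R,7S,8R,11R,12S)-3-(tert-butyldimethylsilyloxy)-4,7:11,12-diepoxy-4,8,12-trimethyl-8-(triethylsilyloxy)cyclotetradecyl]prop-2-enoate (not isolated) | C=C(C(=O)OC(C)(C)C)[C@H]1C[C@H](O[Si](C)(C)C(C)(C)C)[C@@]2(C)CC[C@H](O2)[C@](C)(O[Si](CC)(CC)CC)CC[C@H]2O[C@@]2(C)CC1 | intermediate
21 | (1R,3S,4R,7S,8R,11R,12R)-3-(tert-butyldimethylsilyloxy)-4,7-epoxy-11-hydroxy-8-(triethylsilyloxy)cembr-15(17)-en-16,12-olide | C=C1C(=O)O[C@]2(C)CC[C@@H]1C[C@H](O[Si](C)(C)C(C)(C)C)[C@@]1(C)CC[C@H](O1)[C@](C)(O[Si](CC)(CC)CC)CC[C@H]2O | intermediate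
22 | (1R,3S,4R,7S,8R,11R,12R)-4,7-epoxy-3,8,11-trihydroxycembr-15(17)-en-16,12-olide | C=C1C(=O)O[C@]2(C)CC[C@@H]1C[C@H](O)[C@@]1(C)CC[C@H](O1)[C@](C)(O)CC[C@H]2O | intermediate
23 | querciformolide C, (1R,3S,4R,7S,8R,11R,12R)-3,11-diacetoxy-4,7-epoxy-8-hydroxycembr-15(17)-en-16,12-olide | C=C1C(=O)O[C@]2(C)CC[C@@H]1C[C@H](OC(C)=O)[C@@]1(C)CC[C@H](O1)[C@](C)(O)CC[C@H]2OC(C)=O | target

Total step count: 17. Longest linear sequence: 15 steps (4 to 23, steps 3–17).

Steps most likely to fail

Step 15. The ring closure may lose to intermolecular coupling or protodeboronation, the catalyst may give poor facial selectivity at C1, and the silyl ether on C8 may compete with the ester for the activated epoxide. Fallback: from 18, hydroboration with 9-BBN followed by iodinolysis (I2, NaOMe) would give the primary iodide tert-butyl (2Z,5S,6R,9S,10R,13R,14S)-5-(tert-butyldimethylsilyloxy)-2-(chloromethyl)-6,9:13,14-diepoxy-16-iodo-6,10,14-trimethyl-10-(triethylsilyloxy)hexadec-2-enoate F1. A tin-mediated radical addition–fragmentation macrocyclisation ((Bu3Sn)2, hν, benzene, high dilution) would then join C14 to C1 with loss of the chlorine atom and give 20, expected as a mixture of C1 epimers. After separation, CSA in CH2Cl2 would lactonise 20 and the route is rejoined at 21.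

Step 8. Proton exchange between product and enolate may lead to dialkylation or to epimerisation at the α-alkoxy carbon, and displacement of the β-oxygenated iodide may be slow. Fallback: from 10, condensation with Me2NNH2 would give the N,N-dimethylhydrazone of 10 F2. Metalation at the methyl group with LiN(iPr)2 and alkylation with 3 would give the N,N-dimethylhydrazone of 11 F3. Hydrolysis with aqueous Cu(OAc)2 in THF would return to the route at 11.

Step 12. Addition of the ammonium enolate to the hindered aldehyde may be very slow, and during long exposure to the amine the β-silyloxy group may be lost by elimination. Fallback: from 14, aldol addition of the lithium enolate of tert-butyl 3-(phenylselanyl)propanoate (LiN(iPr)2, THF, −78 °C) would give the β-hydroxy selenide tert-butyl (5S,6R,9S,10R,13R,14S)-5-(tert-butyldimethylsilyloxy)-6,9:13,14-diepoxy-3-hydroxy-6,10,14-trimethyl-2-[(phenylselanyl)methyl]-10-(triethylsilyloxy)hexadec-15-ynoate F4. Oxidation with H2O2 and syn elimination of the selenoxide would return to the route at 16.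

Further compounds
F1 | step 15 | tert-butyl (2Z,5S,6R,9S,10R,13R,14S)-5-(tert-butyldimethylsilyloxy)-2-(chloromethyl)-6,9:13,14-diepoxy-16-iodo-6,10,14-trimethyl-10-(triethylsilyloxy)hexadec-2-enoate | ClC/C(C(=O)OC(C)(C)C)=C\C[C@H](O[Si](C)(C)C(C)(C)C)[C@@]1(C)CC[C@H](O1)[C@](C)(O[Si](CC)(CC)CC)CC[C@H]1O[C@@]1(C)CCI
F2 | step 8 | N,N-dimethylhydrazone of 10 | C=CC[C@H](O[Si](C)(C)C(C)(C)C)[C@@]1(C)CC[C@H](O1)C(C)=NN(C)C
F3 | step 8 | N,N-dimethylhydrazone of 11 | C=CC[C@H](O[Si](C)(C)C(C)(C)C)[C@@]1(C)CC[C@H](O1)C(=NN(C)C)CC[C@H]1O[C@@]1(C)C#C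
F4 | step 12 | tert-butyl (5S,6R,9S,10R,13R,14S)-5-(tert-butyldimethylsilyloxy)-6,9:13,14-diepoxy-3-hydroxy-6,10,14-trimethyl-2-[(phenylselanyl)methyl]-10-(triethylsilyloxy)hexadec-15-ynoate | CC(C)(C)OC(=O)C(C[Se]c1ccccc1)C(O)C[C@H](O[Si](C)(C)C(C)(C)C)[C@@]1(C)CC[C@H](O1)[C@](C)(O[Si](CC)(CC)CC)CC[C@H]1O[C@@]1(C)C#C
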